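## Structural features

The target is a 1,3-diacylglycerol: an (S)-configured glycerol carries an acetate on one primary oxygen, a free secondary hydroxyl, and on the other primary oxygen the ester of a C20 bicyclic acid (labels C1–C10 below are the decalin numbering of that acid). The acid is a cis-fused decalin: ring A (C1, C2, C3, C4, C5, C10) is saturated and carries the carboxyl on C1 and a methyl on C2, ring B (C5, C6, C7, C8, C9, C10) contains the trisubstituted C6=C7 alkene, and C6 bears a 4-methylpent-3-enyl chain. Four stereocentres are contiguous along C2–C1–C10–C5: C10 and C5 are vicinal quaternary carbons with cis angular methyls, the C1 carboxyl is cis to both and trans to the C2 methyl, and a fifth, remote centre sits in the glycerol. Fragile features are the two trisubstituted alkenes (acid, and competition in any hydrogenation), the free 2-hydroxyl flanked by two esters (acyl migration), and the C1–H next to the carbonyl. The carboxyl is neopentyl-like, so its ester is hard to make or cleave by attack at the carbonyl carbon. The real difficulty is the pair of adjacent quaternary carbons together with tertiary C1, all to be set in one relative and absolute sense. The key step exploits the fact that C1 is both α to the carboxyl and bonded to quaternary C10, while C4 of ring A is tied to C1 through C2–C3: with an oxygen on C4 and a C5=C10 alkene, the atoms C1, carboxyl carbon, O, C4, C5 and C10 form the array of an ester-enolate [3,3] shift held inside a δ-lactone.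

## Logic of the disconnections

30 ⇒ 29. The acetyl C–O bond on the primary glycerol oxygen is cut last because this ester is the most labile group and the one that can migrate. The gain is a diol whose two hydroxyls differ in class. The forward step must acetylate only the primary hydroxyl, at low temperature, without moving either acyl group.

29 ⇒ 28 ⇒ 20 ⇒ 18 + 19. The diol is masked as the acetonide, and the ester is cut at the O–CH2 bond, not at the acyl–O bond. The carboxyl of 18 is too hindered for acyl substitution, but its carboxylate can attack the CH2 of activated 19. This buys the glycerol stereocentre and lets the ester double as the carboxyl protecting group through steps 11–16. The demand is that the acetonide survives fluoride, oxidation, olefination and palladium, and comes off without acid damage to the alkenes.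

28 ⇒ 27. A C3=C4 alkene is written into ring A so that the C5–C6 bond can be made by a Heck reaction. The forward step must hydrogenate this cis-disubstituted alkene and leave two trisubstituted alkenes.

27 ⇒ 26. The C5–C6 bond of ring B is cut. C5 is quaternary and sits next to quaternary C10, and a vinyl palladium tethered through C9–C8–C7 can only reach the ring A alkene from the face that carries the tether, which forces the cis fusion. This reduces the bicycle to a monocyclic ring A with a side arm. The demand is 6-exo carbopalladation at a fully substituted alkene carbon.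

26 ⇒ 23 + 24, and 23 ⇒ 22. The C6–chain bond and the C6=C7 bond are cut, so C6 comes from CBr4 as a 1,1-dibromoalkene linchpin. The forward coupling must replace only the bromide trans to the C8 chain, leaving the bromide that is cis to the tether.

22 ⇒ 21 ⇒ 20. These are oxidation-level adjustments of the C7 arm, carried as a silyl ether through the strongly basic key step.

18 ⇒ 15 (key). The C1–C10 bond is cut and O–C4 is reconnected, which is the retro-[3,3] shift of a lactone silyl enolate. Ring A, the quaternary C10 and tertiary C1 are traded for a δ-lactone with one carbinol centre (C4), one methyl centre (C2) and one alkene geometry. Strictly, a six-membered lactone becomes a six-membered carbocycle, so this is a ring transposition of equal size and not a contraction in ring size. Re-derivation of the stereochemistry confirms that the (4R,6R)-cis lactone with the Z alkene leads to (1S,2R,6R)-18, so no configuration needs changing. The demand is a boat transition state that forms a quaternary centre.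

15 ⇒ 14. A C1=C2 alkene is written into the lactone so that the C2 methyl centre can be set by hydride addition anti to the C4 substituent.

14 ⇒ 13 ⇒ 11 + 12. The ring alkene is cut by metathesis and the acrylate C–O bond by acylation. An aldol-type union of 7 with a four-carbon dienolate was set aside because it gives an open E-enoate, which cannot lactonise without double-bond isomerisation next to an ionisable allylic carbinol. Metathesis gives the cis ring alkene directly.

11 ⇒ 7 + 8. The C3–C4 bond is cut. Reagent-controlled methallylboration sets the C4 carbinol, the single stereocentre from which C10, C1 and (through step 8) C2 derive.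

7 ⇒ 6 ⇒ 5 ⇒ 2 + 3 ⇒ 1. The C9–C10 bond is cut at the tetrasubstituted alkene. The Z geometry with cis methyls comes from chelation-controlled enol triflation of 1 and a stereoretentive sp3–sp2 coupling. This reaches 7 in four steps from a commercial keto ester; a route that takes the cis-dimethyl unit from a cyclic precursor would secure the geometry by the ring but needs more steps.

## Other disconnections considered

Alternative 1: The cut is the central C5–C10 bond, which opens both rings to the ten-membered diketone A1 (2,7-dimethylcyclodecane-1,6-dione). Forward, its bis(trimethylsilyl enol ether) A2 would be oxidised by one electron, for example with (NH4)2Ce(NO3)6, so that the two enol α-carbons couple across the ring to the C2-symmetric cis-dione A3.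
- In its favour: both rings and both quaternary centres form in one bond-forming event from a symmetric precursor. On bond and ring economy at the core it is better than the chosen plan, which needs two ring closures (steps 9 and 15).
- Equal or better: the two ketones of A3 are homotopic, so a first mono-functionalisation raises no site-selectivity question. The C6 ketone, enolisable only towards C7, maps onto an alkenyl triflate for the side chain as simply as steps 13–14 do.
- Against it here: A1 is a medium ring that must itself be made. The cis/trans outcome of the transannular coupling depends on the conformation of the ten-membered ring and not on a tether. A3 would be racemic unless resolved.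
- The decisive weakness: C1 and C2 are left blank. A neopentyl ketone must be homologated by one carbon and methylated at C2, and both centres set on a hindered, preformed decalin. The chosen plan sets C1 and C10 in one stereospecific event with C2 already in place.

Alternative 2: The cut is C5–C6 of ring B. Forward, the vinyl bromide A4 (the methyl ester analogue of 26) undergoes intramolecular Heck closure to the cis-fused diene A5.
- In its favour: the tether dictates the cis fusion and the quaternary C5 forms under catalyst turnover.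
- Equal: this is the same reaction as step 15 (26 → 27), so mechanism and risk are identical in both plans.
- Against it as the sole strategic step: it says nothing about how ring A of A4, with C1, C2 and quaternary C10, is obtained. That is the harder half of the problem, which the chosen key step solves.
- Step economy: no difference, because the chosen route contains this step.

Alternative 3: The cuts are C5–C6 and C1–C10 together, leading to the acyclic enyne A6. Forward, a cationic gold catalyst such as Ph3PAuNTf2 activates the C6≡C7 alkyne, C5 of the tetrasubstituted alkene attacks it, and the C10 cation is trapped by C1 of the silyl enol ether to give the bicyclic keto ester A7.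
- In its favour: two rings, two bonds and both quaternary centres in one step from a linear chain, with the cis fusion following from anti addition across the Z alkene. On skeletal step economy this is clearly better than the chosen plan.
- Against it here: the absolute configuration would rest on an enantioselective gold-mediated bicyclisation, a far less settled matter than the reagent-controlled allylboration of step 5. The 6-endo attack at the alkyne competes with 5-exo attack.
- Further cost: A7 carries a C2 ketone and an unset C1. The C2 methyl and the C1/C2 relationship must then be installed on the hindered bicycle, probably through a tetrasubstituted enoate, and the pivalate arm still needs three or more steps to become the side chain. The early gain is spent again.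
- Equal: both plans rely on a Z tetrasubstituted alkene of defined geometry.

Key step: step 9

Assumption: the methallylborane 9 made from the (−)-α-pinene-derived borinate is taken to attack the Re face of enal 7, as such reagents do with simple aldehydes; the antipodal reagent would be used if the sense proved opposite.

## Route

Step 1
Reactants: 1 methyl 2-methyl-3-oxobutanoate
Product: 2 methyl (2Z)-2-methyl-3-{[(trifluoromethyl)sulfonyl]oxy}but-2-enoate
Conditions: Tf2O, 5 M aq. LiOH, toluene, 5 °C
Reagents that add atoms: trifluoromethanesulfonic anhydride, O=S(=O)(OS(=O)(=O)C(F)(F)F)C(F)(F)F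
Why: Lithium chelated between the two carbonyl oxygens holds the enolate in a U shape, so O-triflation puts the triflate cis to the ester and the two methyls cis to each other (stereoselective enol triflate formation); the geometry is to be confirmed by NOE before going on.

Step 2
Reactants: 2 methyl (2Z)-2-methyl-3-{[(trifluoromethyl)sulfonyl]oxy}but-2-enoate; 3 tert-butyldimethyl(prop-2-en-1-yloxy)silane
Product: 5 methyl (2Z)-6-[(tert-butyldimethylsilyl)oxy]-2,3-dimethylhex-2-enoate, via alkylborane 4 (not isolated)
Conditions: 3, 9-BBN-H, THF, 0 °C → rt; then 2, PdCl2(dppf) (5 mol %), 3 M aq. K3PO4, DMF, rt → 50 °C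
Reagents that add atoms: none
Why: Anti-Markovnikov hydroboration gives the primary alkylborane 4, and the B-alkyl Suzuki–Miyaura coupling replaces the triflate with retention of alkene geometry, so the C9 arm ends cis to the ester carbon (future C4) and the cis-dimethyl Z alkene is in place.

Step 3
Reactants: 5 methyl (2Z)-6-[(tert-butyldimethylsilyl)oxy]-2,3-dimethylhex-2-enoate
Product: 6 (2Z)-6-[(tert-butyldimethylsilyl)oxy]-2,3-dimethylhex-2-en-1-ol
Conditions: i-Bu2AlH (2.5 equiv), CH2Cl2, −78 °C; aq. KNaC4H4O6 work-up
Reagents that add atoms: none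
Why: 1,2-Reduction of the enoate by two hydride equivalents at low temperature; the tetrasubstituted alkene and the silyl ether are inert.

Step 4
Reactants: 6 (2Z)-6-[(tert-butyldimethylsilyl)oxy]-2,3-dimethylhex-2-en-1-ol
Product: 7 (2Z)-6-[(tert-butyldimethylsilyl)oxy]-2,3-dimethylhex-2-enal
Conditions: MnO2 (activated, excess), CH2Cl2, rt, dark
Reagents that add atoms: none
Why: Heterogeneous allylic oxidation under neutral conditions stops at the aldehyde and avoids the acid or base that could isomerise the tetrasubstituted Z enal, which is used at once.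

Step 5
Reactants: 7 (2Z)-6-[(tert-butyldimethylsilyl)oxy]-2,3-dimethylhex-2-enal; 8 (2-methylprop-2-en-1-yl)magnesium chloride
Product: 11 (4R,5Z)-9-[(tert-butyldimethylsilyl)oxy]-2,5,6-trimethylnona-1,5-dien-4-ol, via methallylborane 9 (not isolated), via borinate ester 10 (not isolated)
Conditions: (+)-Ipc2BOMe, 8, Et2O, −78 °C → rt; then 7, −78 °C; then 3 M aq. NaOH, 30% H2O2, rt
Reagents that add atoms: none
Why: Brown-type asymmetric allylboration: transmetalation gives allylborane 9, which adds through a closed chair transition state. The isopinocampheyl groups from (−)-α-pinene direct the methallyl group to the Re face of the aldehyde and set the C4 carbinol as R; oxidative work-up cleaves borinate 10.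

Step 6
Reactants: 11 (4R,5Z)-9-[(tert-butyldimethylsilyl)oxy]-2,5,6-trimethylnona-1,5-dien-4-ol; 12 prop-2-enoyl chloride
Product: 13 (4R,5Z)-9-[(tert-butyldimethylsilyl)oxy]-2,5,6-trimethylnona-1,5-dien-4-yl prop-2-enoate
Conditions: Et3N, CH2Cl2, −78 → 0 °C
Reagents that add atoms: none
Why: Plain O-acylation of the secondary allylic alcohol under basic, non-ionising conditions; it supplies C1 and the carboxyl carbon without touching the carbinol centre.

Step 7
Reactants: 13 (4R,5Z)-9-[(tert-butyldimethylsilyl)oxy]-2,5,6-trimethylnona-1,5-dien-4-yl prop-2-enoate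
Product: 14 (6R)-6-{(2Z)-6-[(tert-butyldimethylsilyl)oxy]-3-methylhex-2-en-2-yl}-4-methyl-5,6-dihydro-2H-pyran-2-one
Conditions: second-generation Grubbs catalyst (H2IMes)(PCy3)Cl2Ru=CHPh (5–10 mol %), CH2Cl2 (5 mM), 40 °C
Reagents that add atoms: none
Why: Ring-closing metathesis between the acrylate and the 1,1-disubstituted alkene gives the six-membered unsaturated lactone with loss of ethene. The ring alkene is necessarily cis, and the tetrasubstituted alkene is inert to the catalyst.

Step 8
Reactants: 14 (6R)-6-{(2Z)-6-[(tert-butyldimethylsilyl)oxy]-3-methylhex-2-en-2-yl}-4-methyl-5,6-dihydro-2H-pyran-2-one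
Product: 15 (4R,6R)-6-{(2Z)-6-[(tert-butyldimethylsilyl)oxy]-3-methylhex-2-en-2-yl}-4-methyloxan-2-one
Conditions: Cu(OAc)2·H2O (5 mol %), 1,2-bis(diphenylphosphino)benzene (5 mol %), (EtO)2MeSiH, t-BuOH, toluene, 0 °C → rt
Reagents that add atoms: none
Why: Copper hydride conjugate reduction of the β,β-disubstituted unsaturated lactone. Hydride adds to C2 axially, anti to the pseudo-equatorial alkenyl group on C4, so the methyl ends cis to it (substrate control, the same sense as cuprate additions to 6-substituted dihydropyranones); the isolated tetrasubstituted alkene and the allylic C–O bond are untouched.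

Step 9
Reactants: 15 (4R,6R)-6-{(2Z)-6-[(tert-butyldimethylsilyl)oxy]-3-methylhex-2-en-2-yl}-4-methyloxan-2-one
Product: 18 (1S,2R,6R)-2-{3-[(tert-butyldimethylsilyl)oxy]propyl}-2,3,6-trimethylcyclohex-3-ene-1-carboxylic acid, via silyl ketene acetal 16 (not isolated), via silyl ester 17 (not isolated)
Conditions: LiN(i-Pr)2, THF, −78 °C; Me3SiCl/Et3N (premixed), −78 °C → rt; toluene, 105 °C; then H2O/THF, rt (pH 4–5 work-up)
Reagents that add atoms: none
Why: Deprotonation at C1, the only acidic site, and O-silylation give the cyclic ketene acetal 16, whose array C1=C(OSi)–O–C4–C5=C10 undergoes a concerted suprafacial [3,3] shift; this is the Ireland–Claisen rearrangement of a lactone silyl enolate, the known way from 6-alkenyl δ-lactones to cyclohex-3-enecarboxylic acids. Because C2–C3 ties C1 to C4, a chair is impossible and only a boat-like, bicyclo[2.2.2]-type geometry with the alkenyl group axial on C4 is open, so ring A is closed by the sigmatropic C1–C10 bond formation itself while O–C4 cleavage leaves the C4=C5 ring alkene and the carboxyl at the right oxidation level. C10 is set by chirality transfer from the R carbinol C4 across the Z alkene: the C9 arm takes the inside position and the C10 methyl the outside one, so the methyl ends cis to the carboxyl. C1 is set in the same event because the new bond can form only on the lactone face that carries the alkenyl group, and with the cis-4-methyl lactone this puts the carboxyl trans to the C2 methyl. No facial or regiochemical choice is left to the reagent; what the step needs is a geometrically pure Z alkene and a diastereomerically pure cis lactone, since an E alkene would invert C10 and a trans lactone would give the C2-epimeric series. The boat eclipses C2 with the C9 arm and builds a quaternary centre, so heating in toluene is expected to be necessary, and Et3N keeps the allylic C4–O bond from acid-induced ionisation. Mild aqueous work-up cleaves only the trimethylsilyl ester 17 and leaves the TBS ether.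

Step 10
Reactants: 18 (1S,2R,6R)-2-{3-[(tert-butyldimethylsilyl)oxy]propyl}-2,3,6-trimethylcyclohex-3-ene-1-carboxylic acid; 19 [(4R)-2,2-dimethyl-1,3-dioxolan-4-yl]methanol
Product: 20 [(4S)-2,2-dimethyl-1,3-dioxolan-4-yl]methyl (1S,2R,6R)-2-{3-[(tert-butyldimethylsilyl)oxy]propyl}-2,3,6-trimethylcyclohex-3-ene-1-carboxylate
Conditions: PPh3, DIAD, THF, 0 °C → rt
Reagents that add atoms: none
Why: Mitsunobu esterification: the carboxylate attacks the CH2 of the alkoxyphosphonium ion of 19, so the hindered carbonyl carbon is never the electrophile. The stereocentre of 19 is not touched; its descriptor changes from R to S only through the priority rules.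

Step 11
Reactants: 20 [(4S)-2,2-dimethyl-1,3-dioxolan-4-yl]methyl (1S,2R,6R)-2-{3-[(tert-butyldimethylsilyl)oxy]propyl}-2,3,6-trimethylcyclohex-3-ene-1-carboxylate
Product: 21 [(4S)-2,2-dimethyl-1,3-dioxolan-4-yl]methyl (1S,2R,6R)-2-(3-hydroxypropyl)-2,3,6-trimethylcyclohex-3-ene-1-carboxylate
Conditions: Bu4NF, AcOH (1:1), THF, 0 °C → rt
Reagents that add atoms: none
Why: Fluoride cleavage of the primary silyl ether; buffering with acetic acid keeps the medium near neutral so that neither the acetonide nor the C1 centre is at risk.

Step 12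
Reactants: 21 [(4S)-2,2-dimethyl-1,3-dioxolan-4-yl]methyl (1S,2R,6R)-2-(3-hydroxypropyl)-2,3,6-trimethylcyclohex-3-ene-1-carboxylate
Product: 22 [(4S)-2,2-dimethyl-1,3-dioxolan-4-yl]methyl (1S,2R,6R)-2,3,6-trimethyl-2-(3-oxopropyl)cyclohex-3-ene-1-carboxylate
Conditions: Dess–Martin periodinane, pyridine, CH2Cl2, 0 °C → rt
Reagents that add atoms: none
Why: Dess–Martin oxidation of the primary alcohol to the C7 aldehyde; pyridine buffers the acetic acid released so the acetonide survives.

Step 13
Reactants: 22 [(4S)-2,2-dimethyl-1,3-dioxolan-4-yl]methyl (1S,2R,6R)-2,3,6-trimethyl-2-(3-oxopropyl)cyclohex-3-ene-1-carboxylate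
Product: 23 [(4S)-2,2-dimethyl-1,3-dioxolan-4-yl]methyl (1S,2R,6R)-2-(4,4-dibromobut-3-en-1-yl)-2,3,6-trimethylcyclohex-3-ene-1-carboxylate
Conditions: CBr4, PPh3, 2,6-lutidine, CH2Cl2, 0 °C
Reagents that add atoms: tetrabromomethane, BrC(Br)(Br)Br
Why: Ramirez dibromo-olefination (first stage of the Corey–Fuchs sequence) adds C6 as a CBr2 unit; the amine buffer protects the acetonide from phosphonium bromide acidity.

Step 14
Reactants: 23 [(4S)-2,2-dimethyl-1,3-dioxolan-4-yl]methyl (1S,2R,6R)-2-(4,4-dibromobut-3-en-1-yl)-2,3,6-trimethylcyclohex-3-ene-1-carboxylate; 24 5-bromo-2-methylpent-2-ene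
Product: 26 [(4S)-2,2-dimethyl-1,3-dioxolan-4-yl]methyl (1S,2R,6R)-2-[(3Z)-4-bromo-8-methylnona-3,7-dien-1-yl]-2,3,6-trimethylcyclohex-3-ene-1-carboxylate, via alkylzinc bromide 25 (not isolated)
Conditions: 24, Zn dust, I2 (5 mol %), DMA, 70 °C; then 23, PdCl2(DPEphos) (3 mol %), THF/DMA, 0 °C → rt
Reagents that add atoms: none
Why: Trans-selective Negishi mono-alkylation of a 1,1-dibromoalkene: oxidative addition is faster at the C–Br bond trans to the C8 chain (cis to H), so the homoprenyl group enters trans to the chain and the remaining bromide stays cis to it, the geometry required for ring closure. The ester and acetonide tolerate the organozinc.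

Step 15
Reactants: 26 [(4S)-2,2-dimethyl-1,3-dioxolan-4-yl]methyl (1S,2R,6R)-2-[(3Z)-4-bromo-8-methylnona-3,7-dien-1-yl]-2,3,6-trimethylcyclohex-3-ene-1-carboxylate
Product: 27 [(4S)-2,2-dimethyl-1,3-dioxolan-4-yl]methyl (1S,2R,4aR,8aR)-2,4a,8a-trimethyl-5-(4-methylpent-3-en-1-yl)-1,2,4a,7,8,8a-hexahydronaphthalene-1-carboxylate
Conditions: Pd(OAc)2 (10 mol %), PPh3 (25 mol %), Ag2CO3, MeCN, 80 °C
Reagents that add atoms: none
Why: Intramolecular Heck reaction, 6-exo-trig: the vinylpalladium on C6 adds syn across C4=C5 from the ring A face that carries the C9 tether, so C6 bonds to C5 on that face and the C5 methyl is pushed cis to the C10 methyl. C5 has no hydrogen, so β-hydride elimination can only go towards C3 and gives the C3=C4 alkene; the silver salt removes bromide and limits re-addition of palladium hydride that could move the alkene towards C2.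

Step 16
Reactants: 27 [(4S)-2,2-dimethyl-1,3-dioxolan-4-yl]methyl (1S,2R,4aR,8aR)-2,4a,8a-trimethyl-5-(4-methylpent-3-en-1-yl)-1,2,4a,7,8,8a-hexahydronaphthalene-1-carboxylate
Product: 28 [(4S)-2,2-dimethyl-1,3-dioxolan-4-yl]methyl (1S,2R,4aR,8aR)-2,4a,8a-trimethyl-5-(4-methylpent-3-en-1-yl)-1,2,3,4,4a,7,8,8a-octahydronaphthalene-1-carboxylate
Conditions: H2 (1 atm), RhCl(PPh3)3 (10 mol %), benzene/EtOH, rt
Reagents that add atoms: none
Why: Homogeneous hydrogenation with RhCl(PPh3)3 reduces cis-disubstituted alkenes much faster than trisubstituted ones, so C3=C4 should be saturated while C6=C7 and the side-chain alkene remain; no stereocentre is created.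

Step 17
Reactants: 28 [(4S)-2,2-dimethyl-1,3-dioxolan-4-yl]methyl (1S,2R,4aR,8aR)-2,4a,8a-trimethyl-5-(4-methylpent-3-en-1-yl)-1,2,3,4,4a,7,8,8a-octahydronaphthalene-1-carboxylate
Product: 29 (2S)-2,3-dihydroxypropyl (1S,2R,4aR,8aR)-2,4a,8a-trimethyl-5-(4-methylpent-3-en-1-yl)-1,2,3,4,4a,7,8,8a-octahydronaphthalene-1-carboxylate
Conditions: AcOH/H2O (4:1), 40 °C
Reagents that add atoms: none
Why: Mild acid hydrolysis of the acetonide; aqueous acetic acid is too weak to protonate the trisubstituted alkenes, and the hindered acyl group is not expected to migrate.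

Step 18
Reactants: 29 (2S)-2,3-dihydroxypropyl (1S,2R,4aR,8aR)-2,4a,8a-trimethyl-5-(4-methylpent-3-en-1-yl)-1,2,3,4,4a,7,8,8a-octahydronaphthalene-1-carboxylate
Product: 30 (2S)-3-(acetyloxy)-2-hydroxypropyl (1S,2R,4aR,8aR)-2,4a,8a-trimethyl-5-(4-methylpent-3-en-1-yl)-1,2,3,4,4a,7,8,8a-octahydronaphthalene-1-carboxylate
Conditions: AcCl (1.05 equiv), 2,4,6-collidine, CH2Cl2, −78 °C
Reagents that add atoms: acetyl chloride, CC(=O)Cl
Why: Kinetic acylation with acetyl chloride and a hindered pyridine base at low temperature is selective for primary over secondary hydroxyl; the glycerol centre keeps the configuration brought in with 19, and work-up and chromatography are kept neutral and cold to prevent acetyl migration.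

## Compound list

1 | methyl 2-methyl-3-oxobutanoate | COC(=O)C(C)C(C)=O | starting material
2 | methyl (2Z)-2-methyl-3-{[(trifluoromethyl)sulfonyl]oxy}but-2-enoate | COC(=O)/C(C)=C(/C)OS(=O)(=O)C(F)(F)F | intermediate
3 | tert-butyldimethyl(prop-2-en-1-yloxy)silane | C=CCO[Si](C)(C)C(C)(C)C | starting material
4 | 9-{3-[(tert-butyldimethylsilyl)oxy]propyl}-9-borabicyclo[3.3.1]nonane | CC(C)(C)[Si](C)(C)OCCCB1C2CCCC1CCC2 | intermediate
5 | methyl (2Z)-6-[(tert-butyldimethylsilyl)oxy]-2,3-dimethylhex-2-enoate | COC(=O)/C(C)=C(/C)CCCO[Si](C)(C)C(C)(C)C | intermediate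
6 | (2Z)-6-[(tert-butyldimethylsilyl)oxy]-2,3-dimethylhex-2-en-1-ol | OC/C(C)=C(/C)CCCO[Si](C)(C)C(C)(C)C | intermediate
7 | (2Z)-6-[(tert-butyldimethylsilyl)oxy]-2,3-dimethylhex-2-enal | O=C/C(C)=C(/C)CCCO[Si](C)(C)C(C)(C)C | intermediate
8 | (2-methylprop-2-en-1-yl)magnesium chloride | CC(=C)C[Mg]Cl | starting material
9 | (+)-B-(2-methylprop-2-en-1-yl)diisopinocampheylborane (isopinocampheyl groups from (−)-α-pinene) | CC(=C)CB([C@H]1C[C@H]2C[C@@H]([C@@H]1C)C2(C)C)[C@H]1C[C@H]2C[C@@H]([C@@H]1C)C2(C)C | intermediate
10 | (4R,5Z)-9-[(tert-butyldimethylsilyl)oxy]-2,5,6-trimethylnona-1,5-dien-4-yl diisopinocampheylborinate | CC(=C)C[C@@H](OB([C@H]1C[C@H]2C[C@@H]([C@@H]1C)C2(C)C)[C@H]1C[C@H]2C[C@@H]([C@@H]1C)C2(C)C)/C(C)=C(/C)CCCO[Si](C)(C)C(C)(C)C | intermediate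
11 | (4R,5Z)-9-[(tert-butyldimethylsilyl)oxy]-2,5,6-trimethylnona-1,5-dien-4-ol | CC(=C)C[C@@H](O)/C(C)=C(/C)CCCO[Si](C)(C)C(C)(C)C | intermediate
12 | prop-2-enoyl chloride | C=CC(=O)Cl | starting material
13 | (4R,5Z)-9-[(tert-butyldimethylsilyl)oxy]-2,5,6-trimethylnona-1,5-dien-4-yl prop-2-enoate | C=CC(=O)O[C@H](CC(C)=C)/C(C)=C(/C)CCCO[Si](C)(C)C(C)(C)C | intermediate
14 | (6R)-6-{(2Z)-6-[(tert-butyldimethylsilyl)oxy]-3-methylhex-2-en-2-yl}-4-methyl-5,6-dihydro-2H-pyran-2-one | O=C1C=C(C)C[C@@H](O1)/C(C)=C(/C)CCCO[Si](C)(C)C(C)(C)C | intermediate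
15 | (4R,6R)-6-{(2Z)-6-[(tert-butyldimethylsilyl)oxy]-3-methylhex-2-en-2-yl}-4-methyloxan-2-one (cis lactone, key-step precursor) | O=C1C[C@H](C)C[C@@H](O1)/C(C)=C(/C)CCCO[Si](C)(C)C(C)(C)C | intermediate
16 | (2R,4R)-2-{(2Z)-6-[(tert-butyldimethylsilyl)oxy]-3-methylhex-2-en-2-yl}-4-methyl-6-[(trimethylsilyl)oxy]-3,4-dihydro-2H-pyran | C[Si](C)(C)OC1=C[C@H](C)C[C@@H](O1)/C(C)=C(/C)CCCO[Si](C)(C)C(C)(C)C | intermediate
17 | trimethylsilyl (1S,2R,6R)-2-{3-[(tert-butyldimethylsilyl)oxy]propyl}-2,3,6-trimethylcyclohex-3-ene-1-carboxylate | C[Si](C)(C)OC(=O)[C@H]1[C@H](C)CC=C(C)[C@]1(C)CCCO[Si](C)(C)C(C)(C)C | intermediate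
18 | (1S,2R,6R)-2-{3-[(tert-butyldimethylsilyl)oxy]propyl}-2,3,6-trimethylcyclohex-3-ene-1-carboxylic acid (key-step product) | OC(=O)[C@H]1[C@H](C)CC=C(C)[C@]1(C)CCCO[Si](C)(C)C(C)(C)C | intermediate
19 | [(4R)-2,2-dimethyl-1,3-dioxolan-4-yl]methanol, (R)-solketal | CC1(C)OC[C@@H](CO)O1 | starting material
20 | [(4S)-2,2-dimethyl-1,3-dioxolan-4-yl]methyl (1S,2R,6R)-2-{3-[(tert-butyldimethylsilyl)oxy]propyl}-2,3,6-trimethylcyclohex-3-ene-1-carboxylate | CC1(C)OC[C@@H](COC(=O)[C@H]2[C@H](C)CC=C(C)[C@]2(C)CCCO[Si](C)(C)C(C)(C)C)O1 | intermediate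
21 | [(4S)-2,2-dimethyl-1,3-dioxolan-4-yl]methyl (1S,2R,6R)-2-(3-hydroxypropyl)-2,3,6-trimethylcyclohex-3-ene-1-carboxylate | CC1(C)OC[C@@H](COC(=O)[C@H]2[C@H](C)CC=C(C)[C@]2(C)CCCO)O1 | intermediate
22 | [(4S)-2,2-dimethyl-1,3-dioxolan-4-yl]methyl (1S,2R,6R)-2,3,6-trimethyl-2-(3-oxopropyl)cyclohex-3-ene-1-carboxylate | CC1(C)OC[C@@H](COC(=O)[C@H]2[C@H](C)CC=C(C)[C@]2(C)CCC=O)O1 | intermediate
23 | [(4S)-2,2-dimethyl-1,3-dioxolan-4-yl]methyl (1S,2R,6R)-2-(4,4-dibromobut-3-en-1-yl)-2,3,6-trimethylcyclohex-3-ene-1-carboxylate | CC1(C)OC[C@@H](COC(=O)[C@H]2[C@H](C)CC=C(C)[C@]2(C)CCC=C(Br)Br)O1 | intermediate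
24 | 5-bromo-2-methylpent-2-ene | CC(C)=CCCBr | starting material
25 | (4-methylpent-3-en-1-yl)zinc bromide | CC(C)=CCC[Zn]Br | intermediate
26 | [(4S)-2,2-dimethyl-1,3-dioxolan-4-yl]methyl (1S,2R,6R)-2-[(3Z)-4-bromo-8-methylnona-3,7-dien-1-yl]-2,3,6-trimethylcyclohex-3-ene-1-carboxylate | CC1(C)OC[C@@H](COC(=O)[C@H]2[C@H](C)CC=C(C)[C@]2(C)CC/C=C(\Br)CCC=C(C)C)O1 | intermediate
27 | [(4S)-2,2-dimethyl-1,3-dioxolan-4-yl]methyl (1S,2R,4aR,8aR)-2,4a,8a-trimethyl-5-(4-methylpent-3-en-1-yl)-1,2,4a,7,8,8a-hexahydronaphthalene-1-carboxylate | CC1(C)OC[C@@H](COC(=O)[C@H]2[C@H](C)C=C[C@]3(C)C(CCC=C(C)C)=CCC[C@]23C)O1 | intermediate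
28 | [(4S)-2,2-dimethyl-1,3-dioxolan-4-yl]methyl (1S,2R,4aR,8aR)-2,4a,8a-trimethyl-5-(4-methylpent-3-en-1-yl)-1,2,3,4,4a,7,8,8a-octahydronaphthalene-1-carboxylate | CC1(C)OC[C@@H](COC(=O)[C@H]2[C@H](C)CC[C@]3(C)C(CCC=C(C)C)=CCC[C@]23C)O1 | intermediate
29 | (2S)-2,3-dihydroxypropyl (1S,2R,4aR,8aR)-2,4a,8a-trimethyl-5-(4-methylpent-3-en-1-yl)-1,2,3,4,4a,7,8,8a-octahydronaphthalene-1-carboxylate | OC[C@@H](COC(=O)[C@H]1[C@H](C)CC[C@]2(C)C(CCC=C(C)C)=CCC[C@]12C)O | intermediate
30 | (2S)-3-(acetyloxy)-2-hydroxypropyl (1S,2R,4aR,8aR)-2,4a,8a-trimethyl-5-(4-methylpent-3-en-1-yl)-1,2,3,4,4a,7,8,8a-octahydronaphthalene-1-carboxylate (CNP0146255.1) | CC(=O)OC[C@H](O)COC(=O)[C@H]1[C@H](C)CC[C@]2(C)C(CCC=C(C)C)=CCC[C@]12C | target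

## Step count and least certain steps

Total step count: 18. Longest linear sequence: 18 steps (1 → 30). Partners 3, 8, 12, 19 and 24 are purchased, and 4, 9 and 25 are made and used in the same flask.

**Step 9 (key step).** Most likely failure: the [3,3] shift is slow, because the only available boat eclipses C2 with the C9 arm and builds a quaternary centre. At the temperature then needed, ionisation of the allylic C4–O bond next to the tetrasubstituted alkene, or loss of the labile trimethylsilyl ketene acetal, can overtake the rearrangement. Fallback, setting out from 6 and returning at 18: esterify 6 with (3R)-3-methylhex-5-enoic acid F1 (DCC, DMAP) to the allylic ester (2Z)-6-[(tert-butyldimethylsilyl)oxy]-2,3-dimethylhex-2-en-1-yl (3R)-3-methylhex-5-enoate F2. Run the acyclic Ireland–Claisen rearrangement through a chair (LiN(i-Pr)2, Me3SiCl, THF, −78 → 60 °C, with THF or THF/DMPU chosen to give the ketene acetal geometry that matches the C1/C10 relationship) to the diene acid (2S,3R)-2-{(3R)-6-[(tert-butyldimethylsilyl)oxy]-2,3-dimethylhex-1-en-3-yl}-3-methylhex-5-enoic acid F3. Then close ring A by ring-closing metathesis of the allyl and isopropenyl groups (second-generation Grubbs catalyst) to reach 18. The price is that C2 exerts only modest 1,2-induction on the open-chain enolate, so a diastereomer separation should be expected.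

**Step 15.** Most likely failure: carbopalladation at the fully substituted C5 next to quaternary C10 does not occur. The reactive conformer needs the C9 arm axial and syn to the C2 methyl, so protodebromination or 7-endo closure may compete, and re-addition of palladium hydride may move the new alkene towards C2. Fallback, setting out from 26 and returning at 28: vinyl radical cyclisation (Bu3SnH, AIBN, benzene, 80 °C, slow addition). The C6 radical should add 6-exo to C5 on the tether face and the C4 radical is then reduced, giving 28 directly and bypassing step 16. This fallback passes through no new isolated compound (F0).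

**Step 16.** Most likely failure: loss of chemoselectivity. C3=C4 is cis-disubstituted but flanked by C2 and quaternary C5, so the unhindered trisubstituted side-chain alkene may be reduced at a comparable rate. Fallback, setting out from 23 and returning at 28, with the side-chain alkene built only after the hydrogenation:
- Negishi coupling of 23 with commercial (3-ethoxy-3-oxopropyl)zinc bromide under the step 14 catalyst gives the bromo ester [(4S)-2,2-dimethyl-1,3-dioxolan-4-yl]methyl (1S,2R,6R)-2-[(3Z)-4-bromo-7-ethoxy-7-oxohept-3-en-1-yl]-2,3,6-trimethylcyclohex-3-ene-1-carboxylate F4.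
- Heck closure as in step 15 gives the diene ester F5.
- Hydrogenation, now with only the hindered ring alkene C6=C7 as competitor, gives the monoene ester F6.
- i-Bu2AlH at −78 °C reduces the unhindered ethyl ester to the aldehyde F7.
- Wittig reaction with isopropylidenetriphenylphosphorane gives 28.

**Step 14.** Most likely failure: erosion of trans selectivity or double coupling, together with β-hydride elimination from the alkylpalladium, giving bromoalkene isomers of which only the Z one can cyclise. Fallback, setting out from 22 and returning at 27: Stork–Zhao-type olefination. The ylide from (5-methylhex-4-en-1-yl)triphenylphosphonium bromide F8 is iodinated (I2) and deprotonated again (NaN(SiMe3)2), then added to 22 at −78 °C to give the (Z)-vinyl iodide [(4S)-2,2-dimethyl-1,3-dioxolan-4-yl]methyl (1S,2R,6R)-2-[(3Z)-4-iodo-8-methylnona-3,7-dien-1-yl]-2,3,6-trimethylcyclohex-3-ene-1-carboxylate F9. This is cyclised under the step 15 conditions to 27.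

**Step 18.** Most likely failure: incomplete primary selectivity, followed by acetyl migration between O-3 and O-2 during work-up, giving regioisomeric acetates that are hard to separate. Fallback, setting out from 29 and returning at 30, forming the C–O bond by substitution instead of acylation: selective primary sulfonylation (TsCl, Bu2SnO cat., Et3N) to the monotosylate F10, closure with K2CO3 to the glycidyl ester (2S)-oxiran-2-ylmethyl (1S,2R,4aR,8aR)-2,4a,8a-trimethyl-5-(4-methylpent-3-en-1-yl)-1,2,3,4,4a,7,8,8a-octahydronaphthalene-1-carboxylate F11, and opening of the epoxide at its terminal carbon with AcOH/CsOAc to give 30. No bond to the glycerol stereocentre is broken.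

## Further compounds

F1 | step 9 | (3R)-3-methylhex-5-enoic acid | OC(=O)C[C@H](C)CC=C
F2 | step 9 | (2Z)-6-[(tert-butyldimethylsilyl)oxy]-2,3-dimethylhex-2-en-1-yl (3R)-3-methylhex-5-enoate | C=CC[C@@H](C)CC(=O)OC/C(C)=C(/C)CCCO[Si](C)(C)C(C)(C)C
F3 | step 9 | (2S,3R)-2-{(3R)-6-[(tert-butyldimethylsilyl)oxy]-2,3-dimethylhex-1-en-3-yl}-3-methylhex-5-enoic acid | OC(=O)[C@@H]([C@H](C)CC=C)[C@@](C)(CCCO[Si](C)(C)C(C)(C)C)C(C)=C
F0 | step 15 | none | none
F4 | step 16 | [(4S)-2,2-dimethyl-1,3-dioxolan-4-yl]methyl (1S,2R,6R)-2-[(3Z)-4-bromo-7-ethoxy-7-oxohept-3-en-1-yl]-2,3,6-trimethylcyclohex-3-ene-1-carboxylate | CC1(C)OC[C@@H](COC(=O)[C@H]2[C@H](C)CC=C(C)[C@]2(C)CC/C=C(\Br)CCC(=O)OCC)O1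
F5 | step 16 | [(4S)-2,2-dimethyl-1,3-dioxolan-4-yl]methyl (1S,2R,4aR,8aR)-5-(3-ethoxy-3-oxopropyl)-2,4a,8a-trimethyl-1,2,4a,7,8,8a-hexahydronaphthalene-1-carboxylate | CC1(C)OC[C@@H](COC(=O)[C@H]2[C@H](C)C=C[C@]3(C)C(CCC(=O)OCC)=CCC[C@]23C)O1
F6 | step 16 | [(4S)-2,2-dimethyl-1,3-dioxolan-4-yl]methyl (1S,2R,4aR,8aR)-5-(3-ethoxy-3-oxopropyl)-2,4a,8a-trimethyl-1,2,3,4,4a,7,8,8a-octahydronaphthalene-1-carboxylate | CC1(C)OC[C@@H](COC(=O)[C@H]2[C@H](C)CC[C@]3(C)C(CCC(=O)OCC)=CCC[C@]23C)O1
F7 | step 16 | [(4S)-2,2-dimethyl-1,3-dioxolan-4-yl]methyl (1S,2R,4aR,8aR)-2,4a,8a-trimethyl-5-(3-oxopropyl)-1,2,3,4,4a,7,8,8a-octahydronaphthalene-1-carboxylate | CC1(C)OC[C@@H](COC(=O)[C@H]2[C@H](C)CC[C@]3(C)C(CCC=O)=CCC[C@]23C)O1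
F8 | step 14 | (5-methylhex-4-en-1-yl)triphenylphosphonium bromide | CC(C)=CCCC[P+](c1ccccc1)(c1ccccc1)c1ccccc1.[Br-]
F9 | step 14 | [(4S)-2,2-dimethyl-1,3-dioxolan-4-yl]methyl (1S,2R,6R)-2-[(3Z)-4-iodo-8-methylnona-3,7-dien-1-yl]-2,3,6-trimethylcyclohex-3-ene-1-carboxylate | CC1(C)OC[C@@H](COC(=O)[C@H]2[C@H](C)CC=C(C)[C@]2(C)CC/C=C(\I)CCC=C(C)C)O1
F10 | step 18 | 2-hydroxy-3-[(4-methylbenzenesulfonyl)oxy]propyl (1S,2R,4aR,8aR)-2,4a,8a-trimethyl-5-(4-methylpent-3-en-1-yl)-1,2,3,4,4a,7,8,8a-octahydronaphthalene-1-carboxylate (glycerol configuration as in 29) | Cc1ccc(cc1)S(=O)(=O)OC[C@@H](COC(=O)[C@H]2[C@H](C)CC[C@]3(C)C(CCC=C(C)C)=CCC[C@]23C)O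
F11 | step 18 | (2S)-oxiran-2-ylmethyl (1S,2R,4aR,8aR)-2,4a,8a-trimethyl-5-(4-methylpent-3-en-1-yl)-1,2,3,4,4a,7,8,8a-octahydronaphthalene-1-carboxylate | C1[C@@H](COC(=O)[C@H]2[C@H](C)CC[C@]3(C)C(CCC=C(C)C)=CCC[C@]23C)O1
A1 | alternative 1 | 2,7-dimethylcyclodecane-1,6-dione | CC1CCCC(=O)C(C)CCCC1=O
A2 | alternative 1 | 2,7-dimethyl-1,6-bis[(trimethylsilyl)oxy]cyclodeca-1,6-diene | CC1=C(O[Si](C)(C)C)CCCC(C)=C(O[Si](C)(C)C)CCC1
A3 | alternative 1 | cis-4a,8a-dimethyloctahydronaphthalene-1,5-dione (C2-symmetric, enantiomer as drawn) | O=C1CCC[C@]2(C)C(=O)CCC[C@]12C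
A4 | alternative 2 | methyl (1S,2R,6R)-2-[(3Z)-4-bromo-8-methylnona-3,7-dien-1-yl]-2,3,6-trimethylcyclohex-3-ene-1-carboxylate | COC(=O)[C@H]1[C@H](C)CC=C(C)[C@]1(C)CC/C=C(\Br)CCC=C(C)C
A5 | alternative 2 | methyl (1S,2R,4aR,8aR)-2,4a,8a-trimethyl-5-(4-methylpent-3-en-1-yl)-1,2,4a,7,8,8a-hexahydronaphthalene-1-carboxylate | COC(=O)[C@H]1[C@H](C)C=C[C@]2(C)C(CCC=C(C)C)=CCC[C@]12C
A6 | alternative 3 | methyl (6Z)-14-[(2,2-dimethylpropanoyl)oxy]-6,7-dimethyl-3-[(trimethylsilyl)oxy]tetradeca-2,6-dien-10-ynoate | COC(=O)C=C(O[Si](C)(C)C)CC/C(C)=C(/C)CCC#CCCCOC(=O)C(C)(C)C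
A7 | alternative 3 | methyl cis-5-{3-[(2,2-dimethylpropanoyl)oxy]propyl}-4a,8a-dimethyl-2-oxo-1,2,3,4,4a,7,8,8a-octahydronaphthalene-1-carboxylate | COC(=O)C1C(=O)CC[C@]2(C)C(CCCOC(=O)C(C)(C)C)=CCC[C@]12C
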